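Two orders are asked, both at one moment of a flask not yet run.

| flask | L | D | Q | remark |
|---|---|---|---|---|
| cedar | 0.050 M | 1.2 equiv | 0.07 mol% | run made earlier |
| elm | 0.050 M | 1.2 equiv | 0.11 mol% | run made earlier |
| alder | 0.10 M | 1.2 equiv | 0.05 mol% | run made earlier |
| flask | 0.050 M | 1.20 equiv | 0.05 mol% |  |

| run | time / min | E / % |
|---|---|---|
| cedar | 0.167 | 11.4 |
| cedar | 0.500 | 37.3 |
| cedar | 0.833 | 54.9 |
| cedar | 1.33 | 69.8 |
| cedar | 2.00 | 81.3 |
| cedar | 2.50 | 85.3 |
| cedar | 3.00 | 88.6 |
| elm | 0.417 | 48.7 |
| elm | 0.833 | 70.2 |
| elm | 1.33 | 80.7 |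
| elm | 1.50 | 84.2 |
| elm | 2.00 | 87.4 |
| elm | 2.50 | 91.8 |
| elm | 3.00 | 93.9 |
| alder | 0.250 | 43.5 |
| alder | 0.417 | 60.7 |
| alder | 0.833 | 81.5 |
| alder | 1.50 | 92.2 |
| alder | 3.00 | 98.2 |

(each reading ± 0.5 percentage points)

- apparent order in D when 50% of the L are converted (percent change of the rate of making E for one percent more D charged)
- apparent order in Q when 50% of the L are converted (percent change of the rate of making E for one percent more Q charged)

The proposed steps are L + Q → Q + J, D + Q + J → Q + E and Q ⇌ Z. The first two each carry c_Q once, so at equal c_L and equivalents we expect one run to repeat another on a clock stretched by the loading. For this flask that gives the clock factor, its loading over cedar's, 0.714. But Q ⇌ Z keeps its own clock, so the factor is an approximation.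

The moment of 50% conversion, 0.155 min, then falls at 0.111 min on cedar's clock, earlier than cedar's first reading at 0.167 min. During the lag we take E as growing with the square of time, so that reading of 11.4% gives our own estimate of 5.04% E, which leaves 45.0% as J.

The rate of making E goes with c_D c_Q c_J. More D leaves the conversion unchanged but raises E about in proportion, and that E comes out of J. So the order in D falls short of 1 by the ratio of E to J, 0.112, and we reckon 0.888. As far as the clock factor holds, more Q shortens the clock and leaves E at that conversion unchanged, so we reckon 1 for Q.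

The forecast gives 0.9 for D (0.78 to 1), on the ground that “More D drains J slightly”, and 1 for Q (0.88 to 1.2).

The simulation gives 0.88 for D and 1.1 for Q.

    L + Q → Q + J (k = 3900 /M/s)
    D + Q + J → Q + E (k = 22000 /M²/s)
    Q ⇌ Z (K = 0.610, k = 0.100 /s)

At 0.156 min the flask makes J 3.52 times faster than it uses it up, each step taken net, and the half-life of J by the D step at that moment, 0.56 min, is longer than the time gone by; at 0.500 min the flask holds J 59.5% beside E 26.4%. The clock factor puts that time at 0.357 min on cedar's clock, between cedar's readings of 11.4% and 37.3%, and the same stretch puts elm's 0.833 min at 1.31 min, beside cedar's 69.8% at 1.33 min, where elm read 70.2%.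

(The numbers in the tables were generated by integration for an exercise, and the scatter is random.)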